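In the target, ring A (C10–C1–C2–C3–C4–C5) holds its ketone carbon C2 directly across from the quaternary carbon C5, which also belongs to ring B (C5–C6–C7–C8–C9–C10). Cutting the C9–C10 bond therefore uncovers a 4-methyl-4-alkylcyclohexa-2,5-dienone with constitutionally identical C3=C4 and C1=C10 enone arms. A carbene-catalysed intramolecular Stetter reaction reverses this cut: the C9 aldehyde, as an acyl anion equivalent, attacks C10, which closes ring B, sets the cis C5/C10 ring fusion and keeps the other enone for the C4 methyl. The precursor is the dienone bearing on C5 the C6–C9 chain with the (S)-configured isopropenyl carbon C7 and the free C9 aldehyde.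

Key step: step 9

Remark on numbering and configuration: target numbering is kept for all intermediates, and β is the face of the C5 methyl group. Read from the SMILES, the target is 4S,5R,7R,8R,9S,10S. It is cis-fused, with the C4 and C5 methyl groups, H10 and the C7 isopropenyl group β and both ester oxygens α. In the ring B chair with equatorial isopropenyl, the C8 acetate is equatorial and the C9 tiglate axial. The dienone aldehyde 15 is (S) at C7 and the cyclisation product 16 is (5R,7S,10S); no change to either structure is needed, and the later change of the C7 descriptor to R reflects CIP priorities only.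

Remark on the C8 oxygen: an electrophile should enter the C8–C9 enolate axially from the β face, which is the wrong face for oxygen. The acetate is therefore brought in by SN2 inversion of the axial bromide, and C8 is left unbranched in the precursor so that the aldehyde stays reactive.

Assumption on ligand sense: (S)-BINAP is taken to give (R)-6. If this sense proves opposite, the antipodal ligand is used and nothing else changes. The enantiomer of the triazolium salt is chosen to match the chair preference of 15.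

Step 1
Reactants: 1 but-3-en-1-ol
Product: 2 tert-butyl(but-3-en-1-yloxy)diphenylsilane
Conditions: tBuPh2SiCl, imidazole, CH2Cl2, 0 °C → rt
Reagents that add atoms: tert-butyl(chloro)diphenylsilane, CC(C)(C)[Si](Cl)(c1ccccc1)c1ccccc1
Why: Silylation of a primary alcohol with a silyl chloride and imidazole is routine, and the tert-butyldiphenylsilyl ether is chosen because it should survive the aqueous acid of steps 4 and 5 and the strong bases of steps 4 and 6 (O-silylation).

Step 2
Reactants: 2 tert-butyl(but-3-en-1-yloxy)diphenylsilane; 3 methyl vinyl ketone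
Product: 4 (E)-6-[(tert-butyldiphenylsilyl)oxy]hex-3-en-2-one
Conditions: second-generation Grubbs catalyst, (H2IMes)(PCy3)Cl2Ru=CHPh (3 mol %), 3 (3 equiv), CH2Cl2, 40 °C
Reagents that add atoms: none
Why: Olefin cross-metathesis of a terminal alkene with an electron-poor vinyl ketone is a well-matched pairing that should give the (E)-enone selectively with loss of ethene.

Step 3
Reactants: 4 (E)-6-[(tert-butyldiphenylsilyl)oxy]hex-3-en-2-one; 5 isopropenylboronic acid pinacol ester
Product: 6 (R)-4-{2-[(tert-butyldiphenylsilyl)oxy]ethyl}-5-methylhex-5-en-2-one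
Conditions: Rh(acac)(C2H4)2 (3 mol %), (S)-BINAP (3.3 mol %), 5 (2.5 equiv), 1,4-dioxane–H2O (10:1), 100 °C
Reagents that add atoms: none
Why: In this rhodium-catalysed asymmetric conjugate addition (Hayashi–Miyaura reaction) the BINAP-bound alkenylrhodium species adds the isopropenyl group to one enantioface of the (E)-enone and so sets C7, (S)-BINAP being expected to give the (R)-ketone by analogy with aryl transfer to (E)-alk-3-en-2-ones.

Step 4
Reactants: 6 (R)-4-{2-[(tert-butyldiphenylsilyl)oxy]ethyl}-5-methylhex-5-en-2-one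
Product: 8 (2RS,4S)-4-{2-[(tert-butyldiphenylsilyl)oxy]ethyl}-2,5-dimethylhex-5-enal, via methyl enol ether 7 (not isolated)
Conditions: Ph3P(CH2OMe)Cl, KN(SiMe3)2, THF, 0 °C → rt; then 1 M aq. HCl, THF, rt
Reagents that add atoms: (methoxymethyl)triphenylphosphonium chloride, COC[P+](c1ccccc1)(c1ccccc1)c1ccccc1.[Cl-]; water, O
Why: Wittig methoxymethylenation of the methyl ketone and mild acid hydrolysis of the enol ether is the standard one-carbon homologation to an α-methyl aldehyde, the new centre at the future C5 being left as a mixture because it loses its stereogenicity in step 6, while C7 lies β to the carbonyl group and cannot epimerise.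

Step 5
Reactants: 8 (2RS,4S)-4-{2-[(tert-butyldiphenylsilyl)oxy]ethyl}-2,5-dimethylhex-5-enal; 3 methyl vinyl ketone
Product: 11 4-[(2S)-2-{2-[(tert-butyldiphenylsilyl)oxy]ethyl}-3-methylbut-3-en-1-yl]-4-methylcyclohex-2-en-1-one (both C4 epimers of the ring), via pyrrolidine enamine 9 (not isolated), via keto aldehyde 10 (not isolated)
Conditions: pyrrolidine (1.2 equiv), toluene, reflux (Dean–Stark); 3 (1.5 equiv), rt; then AcOH–NaOAc–H2O, 80 °C
Reagents that add atoms: none
Why: The Stork enamine adds to methyl vinyl ketone in a Michael reaction that creates the quaternary C5, and hydrolysis followed by amine-salt-mediated aldol condensation completes a Robinson annulation to the 4,4-disubstituted cyclohex-2-enone without strong acid or hydroxide.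

Step 6
Reactants: 11 4-[(2S)-2-{2-[(tert-butyldiphenylsilyl)oxy]ethyl}-3-methylbut-3-en-1-yl]-4-methylcyclohex-2-en-1-one
Product: 13 4-[(2S)-2-{2-[(tert-butyldiphenylsilyl)oxy]ethyl}-3-methylbut-3-en-1-yl]-4-methylcyclohexa-2,5-dien-1-one, via trimethylsilyl dienol ether 12 (not isolated)
Conditions: LiN(iPr)2, Me3SiCl, THF, −78 °C; then Pd(OAc)2 (1.1 equiv), MeCN, rt
Reagents that add atoms: none
Why: In this Saegusa–Ito oxidation the amide base can deprotonate only the α′ methylene because the γ carbon is quaternary, and divalent palladium turns the resulting 2-silyloxydiene into the cross-conjugated dienone, in which C5 is no longer a stereocentre.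

Step 7
Reactants: 13 4-[(2S)-2-{2-[(tert-butyldiphenylsilyl)oxy]ethyl}-3-methylbut-3-en-1-yl]-4-methylcyclohexa-2,5-dien-1-one
Product: 14 4-[(2S)-2-(2-hydroxyethyl)-3-methylbut-3-en-1-yl]-4-methylcyclohexa-2,5-dien-1-one
Conditions: Bu4NF, AcOH, THF, 0 °C → rt
Reagents that add atoms: none
Why: Fluoride cleaves the silicon–oxygen bond of the silyl ether, and acetic acid buffers the alkoxide so that it cannot add to the dienone (desilylation).

Step 8
Reactants: 14 4-[(2S)-2-(2-hydroxyethyl)-3-methylbut-3-en-1-yl]-4-methylcyclohexa-2,5-dien-1-one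
Product: 15 (3S)-4-methyl-3-[(1-methyl-4-oxocyclohexa-2,5-dien-1-yl)methyl]pent-4-enal
Conditions: Dess–Martin periodinane, CH2Cl2, rt
Reagents that add atoms: none
Why: Dess–Martin oxidation takes the primary alcohol to the aldehyde without over-oxidation and leaves the dienone and the 1,1-disubstituted alkene untouched.

Step 9
Reactants: 15 (3S)-4-methyl-3-[(1-methyl-4-oxocyclohexa-2,5-dien-1-yl)methyl]pent-4-enal
Product: 16 (5R,7S,10S)-5-methyl-7-(prop-1-en-2-yl)-cis-decal-3-ene-2,9-dione (target numbering; C5 methyl, H10 and C7 isopropenyl all β)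
Conditions: cis-2-(pentafluorophenyl)-5a,10b-dihydro-4H,6H-indeno[2,1-b][1,2,4]triazolo[4,3-d][1,4]oxazin-2-ium tetrafluoroborate (20 mol %, enantiomer matched to 15), KN(SiMe3)2 (20 mol %), toluene (0.02 M), 23 °C
Reagents that add atoms: none
Why: Deprotonation of the triazolium salt gives the carbene, which adds to the C9 aldehyde; proton transfer gives the Breslow intermediate, an acyl anion equivalent that adds to C10 of one enone arm, and proton transfer with release of the carbene gives the C9 ketone. The closest known reaction type is the carbene-catalysed intramolecular Stetter desymmetrisation of 4,4-disubstituted cyclohexa-2,5-dienones that carry a tethered aldehyde. Ring B closes in the 6-exo-trig mode. C10 is set by geometry, since the tether reaches only the dienone face from which it hangs, so the new C9–C10 bond is cis to C5–C6 and the ring fusion is cis; C5 becomes stereogenic through the choice of arm, which the C7 stereocentre and the catalyst control together. The step needs selectivity between the two diastereotopic enone arms and preference for ring closure over aldehyde self-condensation: in the chair-like transition state the spectator arm must sit axial and the C5 methyl equatorial on the nascent ring B, so only attack on one arm keeps the C7 isopropenyl group equatorial (the other arm would place it 1,3-diaxial to the spectator arm), and the unbranched C8 methylene, the matched catalyst antipode and high dilution favour the cyclisation.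

Step 10
Reactants: 16 (5R,7S,10S)-5-methyl-7-(prop-1-en-2-yl)-cis-decal-3-ene-2,9-dione
Product: 18 (4S,5R,7S,10S)-4,5-dimethyl-7-(prop-1-en-2-yl)-2-[(triisopropylsilyl)oxy]-cis-decal-2-en-9-one, via lithium enolate 17 (not isolated)
Conditions: Me2CuLi (from MeLi, CuI; 1.5 equiv), Et2O, −78 °C; then iPr3SiOTf, −78 → 0 °C
Reagents that add atoms: lithium dimethylcuprate, [Li+].C[Cu-]C; triisopropylsilyl trifluoromethanesulfonate, CC(C)[Si](OS(=O)(=O)C(F)(F)F)(C(C)C)C(C)C
Why: Conjugate addition of the Gilman cuprate to the remaining enone and O-silylation of the regiodefined enolate should place the methyl group on C4 from the convex β face of the cis-fused bicycle, the face of H10 and of the C5 methyl group, because ring B screens the α face through the C5–C6 and C10–C9 bonds, and the silyl enol ether then masks the C2 ketone.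

Step 11
Reactants: 18 (4S,5R,7S,10S)-4,5-dimethyl-7-(prop-1-en-2-yl)-2-[(triisopropylsilyl)oxy]-cis-decal-2-en-9-one
Product: 20 (4S,5R,7R,8S,10S)-8-bromo-4,5-dimethyl-7-(prop-1-en-2-yl)-2-[(triisopropylsilyl)oxy]-cis-decal-2-en-9-one (8β-bromide), via lithium enolate 19 (not isolated)
Conditions: LiN(SiMe3)2 (1.1 equiv), THF, −78 °C; then N-bromosuccinimide (1.05 equiv), −78 °C; AcOH quench
Reagents that add atoms: N-bromosuccinimide, O=C1CCC(=O)N1Br
Why: Kinetic deprotonation of the C9 ketone takes the C8 methylene in preference to the hindered ring-fusion C10–H, and electrophilic bromination of the enolate follows the stereoelectronic preference for axial attack, here on the open β face, to give the axial 8β-bromide (α-halogenation of an enolate).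

Step 12
Reactants: 20 (4S,5R,7R,8S,10S)-8-bromo-4,5-dimethyl-7-(prop-1-en-2-yl)-2-[(triisopropylsilyl)oxy]-cis-decal-2-en-9-one
Product: 21 (4S,5R,7R,8R,10S)-4,5-dimethyl-9-oxo-7-(prop-1-en-2-yl)-2-[(triisopropylsilyl)oxy]-cis-decal-2-en-8-yl acetate (8α-acetate)
Conditions: Bu4NOAc (2 equiv), acetone, 0 °C → rt
Reagents that add atoms: tetrabutylammonium acetate, CCCC[N+](CCCC)(CCCC)CCCC.CC(=O)[O-]
Why: SN2 displacement of an α-bromo ketone by acetate is fast and goes with inversion, so that the axial 8β-bromide should give the equatorial 8α-acetate, trans to the C7 isopropenyl group.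

Step 13
Reactants: 21 (4S,5R,7R,8R,10S)-4,5-dimethyl-9-oxo-7-(prop-1-en-2-yl)-2-[(triisopropylsilyl)oxy]-cis-decal-2-en-8-yl acetate
Product: 22 (4S,5R,7R,8R,9S,10S)-9-hydroxy-4,5-dimethyl-7-(prop-1-en-2-yl)-2-[(triisopropylsilyl)oxy]-cis-decal-2-en-8-yl acetate
Conditions: L-Selectride, Li[(sec-Bu)3BH] (1.2 equiv), THF, −78 °C; AcOH quench at −78 °C
Reagents that add atoms: none
Why: The bulky borohydride should attack the C9 carbonyl along the equatorial trajectory from the β face, since the axial α trajectory is blocked by the axial C5–C4 bond, which gives the axial 9α-alcohol cis to the C8 acetate, while the esters and the silyl enol ether do not react at −78 °C (diastereoselective ketone reduction).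

Step 14
Reactants: 22 (4S,5R,7R,8R,9S,10S)-9-hydroxy-4,5-dimethyl-7-(prop-1-en-2-yl)-2-[(triisopropylsilyl)oxy]-cis-decal-2-en-8-yl acetate
Product: 23 (4S,5R,7R,8R,9S,10S)-8-acetoxy-4,5-dimethyl-7-(prop-1-en-2-yl)-2-[(triisopropylsilyl)oxy]-cis-decal-2-en-9-yl (E)-2-methylbut-2-enoate
Conditions: tigloyl chloride (3 equiv), DMAP (cat.), pyridine, CH2Cl2, 0 → 40 °C
Reagents that add atoms: (E)-2-methylbut-2-enoyl chloride (tigloyl chloride), C/C=C(\C)C(=O)Cl
Why: DMAP-catalysed acylation by the acid chloride esterifies the hindered axial alcohol under non-alkoxide conditions that disfavour acetyl migration from O8 to O9, and the (E) geometry of the tigloyl group is retained.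

Step 15
Reactants: 23 (4S,5R,7R,8R,9S,10S)-8-acetoxy-4,5-dimethyl-7-(prop-1-en-2-yl)-2-[(triisopropylsilyl)oxy]-cis-decal-2-en-9-yl (E)-2-methylbut-2-enoate
Product: 24 (4S,5R,7R,8R,9S,10S)-8-acetoxy-4,5-dimethyl-2-oxo-7-(prop-1-en-2-yl)-cis-decalin-9-yl (E)-2-methylbut-2-enoate (target)
Conditions: HF·pyridine, THF, 0 °C → rt
Reagents that add atoms: none
Why: Fluoride-assisted protodesilylation of the silyl enol ether releases the C2 ketone by protonation at C3, which is not a stereocentre, under conditions that the two esters and the alkene tolerate.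

Compound list
1 | but-3-en-1-ol | C=CCCO | starting material
2 | tert-butyl(but-3-en-1-yloxy)diphenylsilane | C=CCCO[Si](c1ccccc1)(c1ccccc1)C(C)(C)C | intermediate
3 | methyl vinyl ketone (but-3-en-2-one) | CC(=O)C=C | starting material
4 | (E)-6-[(tert-butyldiphenylsilyl)oxy]hex-3-en-2-one | CC(=O)/C=C/CCO[Si](c1ccccc1)(c1ccccc1)C(C)(C)C | intermediate
5 | isopropenylboronic acid pinacol ester (4,4,5,5-tetramethyl-2-(prop-1-en-2-yl)-1,3,2-dioxaborolane) | C=C(C)B1OC(C)(C)C(C)(C)O1 | starting material
6 | (R)-4-{2-[(tert-butyldiphenylsilyl)oxy]ethyl}-5-methylhex-5-en-2-one | C=C(C)[C@H](CCO[Si](c1ccccc1)(c1ccccc1)C(C)(C)C)CC(C)=O | intermediate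
7 | (4S)-4-{2-[(tert-butyldiphenylsilyl)oxy]ethyl}-1-methoxy-2,5-dimethylhexa-1,5-diene (E/Z mixture) | C=C(C)[C@H](CCO[Si](c1ccccc1)(c1ccccc1)C(C)(C)C)CC(C)=COC | intermediate
8 | (2RS,4S)-4-{2-[(tert-butyldiphenylsilyl)oxy]ethyl}-2,5-dimethylhex-5-enal | C=C(C)[C@H](CCO[Si](c1ccccc1)(c1ccccc1)C(C)(C)C)CC(C)C=O | intermediate
9 | 1-[(4S)-4-{2-[(tert-butyldiphenylsilyl)oxy]ethyl}-2,5-dimethylhexa-1,5-dien-1-yl]pyrrolidine | C=C(C)[C@H](CCO[Si](c1ccccc1)(c1ccccc1)C(C)(C)C)CC(C)=CN1CCCC1 | intermediate
10 | (2RS,4S)-4-{2-[(tert-butyldiphenylsilyl)oxy]ethyl}-2,5-dimethyl-2-(3-oxobutyl)hex-5-enal | C=C(C)[C@H](CCO[Si](c1ccccc1)(c1ccccc1)C(C)(C)C)CC(C)(C=O)CCC(C)=O | intermediate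
11 | 4-[(2S)-2-{2-[(tert-butyldiphenylsilyl)oxy]ethyl}-3-methylbut-3-en-1-yl]-4-methylcyclohex-2-en-1-one (both ring C4 epimers) | C=C(C)[C@H](CCO[Si](c1ccccc1)(c1ccccc1)C(C)(C)C)CC1(C)CCC(=O)C=C1 | intermediate
12 | ({4-[(2S)-2-{2-[(tert-butyldiphenylsilyl)oxy]ethyl}-3-methylbut-3-en-1-yl]-4-methylcyclohexa-1,5-dien-1-yl}oxy)trimethylsilane | C=C(C)[C@H](CCO[Si](c1ccccc1)(c1ccccc1)C(C)(C)C)CC1(C)CC=C(O[Si](C)(C)C)C=C1 | intermediate
13 | 4-[(2S)-2-{2-[(tert-butyldiphenylsilyl)oxy]ethyl}-3-methylbut-3-en-1-yl]-4-methylcyclohexa-2,5-dien-1-one | C=C(C)[C@H](CCO[Si](c1ccccc1)(c1ccccc1)C(C)(C)C)CC1(C)C=CC(=O)C=C1 | intermediate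
14 | 4-[(2S)-2-(2-hydroxyethyl)-3-methylbut-3-en-1-yl]-4-methylcyclohexa-2,5-dien-1-one | C=C(C)[C@H](CCO)CC1(C)C=CC(=O)C=C1 | intermediate
15 | (3S)-4-methyl-3-[(1-methyl-4-oxocyclohexa-2,5-dien-1-yl)methyl]pent-4-enal | C=C(C)[C@H](CC=O)CC1(C)C=CC(=O)C=C1 | intermediate
16 | (5R,7S,10S)-5-methyl-7-(prop-1-en-2-yl)-cis-decal-3-ene-2,9-dione (target numbering) | C=C(C)[C@H]1C[C@@]2(C)[C@H](CC(=O)C=C2)C(=O)C1 | intermediate
17 | lithium (4S,5R,7S,10S)-4,5-dimethyl-9-oxo-7-(prop-1-en-2-yl)-cis-decal-2-en-2-olate | C=C(C)[C@H]1C[C@@]2(C)[C@H](CC([O-])=C[C@@H]2C)C(=O)C1.[Li+] | intermediate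
18 | (4S,5R,7S,10S)-4,5-dimethyl-7-(prop-1-en-2-yl)-2-[(triisopropylsilyl)oxy]-cis-decal-2-en-9-one | C=C(C)[C@H]1C[C@@]2(C)[C@H](CC(O[Si](C(C)C)(C(C)C)C(C)C)=C[C@@H]2C)C(=O)C1 | intermediate
19 | lithium (4S,5R,7S,10S)-4,5-dimethyl-7-(prop-1-en-2-yl)-2-[(triisopropylsilyl)oxy]-cis-decala-2,8-dien-9-olate | C=C(C)[C@H]1C[C@@]2(C)[C@H](CC(O[Si](C(C)C)(C(C)C)C(C)C)=C[C@@H]2C)C([O-])=C1.[Li+] | intermediate
20 | (4S,5R,7R,8S,10S)-8-bromo-4,5-dimethyl-7-(prop-1-en-2-yl)-2-[(triisopropylsilyl)oxy]-cis-decal-2-en-9-one | C=C(C)[C@H]1C[C@@]2(C)[C@H](CC(O[Si](C(C)C)(C(C)C)C(C)C)=C[C@@H]2C)C(=O)[C@H]1Br | intermediate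
21 | (4S,5R,7R,8R,10S)-4,5-dimethyl-9-oxo-7-(prop-1-en-2-yl)-2-[(triisopropylsilyl)oxy]-cis-decal-2-en-8-yl acetate | C=C(C)[C@H]1C[C@@]2(C)[C@H](CC(O[Si](C(C)C)(C(C)C)C(C)C)=C[C@@H]2C)C(=O)[C@@H]1OC(C)=O | intermediate
22 | (4S,5R,7R,8R,9S,10S)-9-hydroxy-4,5-dimethyl-7-(prop-1-en-2-yl)-2-[(triisopropylsilyl)oxy]-cis-decal-2-en-8-yl acetate | C=C(C)[C@H]1C[C@@]2(C)[C@H](CC(O[Si](C(C)C)(C(C)C)C(C)C)=C[C@@H]2C)[C@H](O)[C@@H]1OC(C)=O | intermediate
23 | (4S,5R,7R,8R,9S,10S)-8-acetoxy-4,5-dimethyl-7-(prop-1-en-2-yl)-2-[(triisopropylsilyl)oxy]-cis-decal-2-en-9-yl (E)-2-methylbut-2-enoate | C=C(C)[C@H]1C[C@@]2(C)[C@H](CC(O[Si](C(C)C)(C(C)C)C(C)C)=C[C@@H]2C)[C@H](OC(=O)/C(C)=C/C)[C@@H]1OC(C)=O | intermediate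
24 | (4S,5R,7R,8R,9S,10S)-8-acetoxy-4,5-dimethyl-2-oxo-7-(prop-1-en-2-yl)-cis-decalin-9-yl (E)-2-methylbut-2-enoate; systematic name (1S,2R,3R,4aR,5S,8aS)-2-acetoxy-4a,5-dimethyl-7-oxo-3-(prop-1-en-2-yl)decahydronaphthalen-1-yl (2E)-2-methylbut-2-enoate | C=C(C)[C@H]1C[C@@]2(C)[C@H](CC(=O)C[C@@H]2C)[C@H](OC(=O)/C(C)=C/C)[C@@H]1OC(C)=O | target

Total step count: 15. Longest linear sequence: 15 steps, from but-3-en-1-ol 1 to 24.

Steps most likely to fail

Step 9. The Breslow intermediate of an unactivated aliphatic aldehyde may close the six-membered ring too slowly, so that aldehyde self-condensation takes over, or weak stereocontrol in the catalyst–substrate pairing may erode the choice between the enone arms. The fallback replaces the polar acyl anion by an acyl radical. It sets out from 15, which Pinnick oxidation (NaClO2, NaH2PO4, 2-methylbut-2-ene) should convert into (3S)-4-methyl-3-[(1-methyl-4-oxocyclohexa-2,5-dien-1-yl)methyl]pent-4-enoic acid F1. Diphenyl diselenide and PBu3 should then give Se-phenyl (3S)-4-methyl-3-[(1-methyl-4-oxocyclohexa-2,5-dien-1-yl)methyl]pent-4-eneselenoate F2. Bu3SnH and AIBN in dilute benzene at 80 °C should generate the acyl radical, which cyclises 6-exo-trig onto C10 under the same chair preference (isopropenyl equatorial, cis fusion by tether geometry), and the route is rejoined at 16.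

Step 10. The equatorial C7 isopropenyl group locks ring B, and in that conformer the C5 methyl group is axial on ring A, so the cuprate may instead attack C4 anti to it from the α face; facial selectivity at C4 may therefore be poor or reversed.

Step 12. The axial bromide has an anti-periplanar axial hydrogen on C7, so loss of HBr to the C7=C8 enone may compete with substitution, and bromide exchange may epimerise C8 before acetate arrives. The fallback introduces oxygen as the electrophile and inverts it afterwards. It sets out from 18: the lithium enolate 19 is oxidised with 2-(phenylsulfonyl)-3-phenyloxaziridine, which should attack the same axial β face and give (4S,5R,7R,8S,10S)-8-hydroxy-4,5-dimethyl-7-(prop-1-en-2-yl)-2-[(triisopropylsilyl)oxy]-cis-decal-2-en-9-one F3. Mitsunobu reaction with acetic acid (PPh3, DIAD, THF) inverts C8 and rejoins the route at 21.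

Further compounds
F1 | step 9 | (3S)-4-methyl-3-[(1-methyl-4-oxocyclohexa-2,5-dien-1-yl)methyl]pent-4-enoic acid | C=C(C)[C@H](CC(=O)O)CC1(C)C=CC(=O)C=C1
F2 | step 9 | Se-phenyl (3S)-4-methyl-3-[(1-methyl-4-oxocyclohexa-2,5-dien-1-yl)methyl]pent-4-eneselenoate | C=C(C)[C@H](CC(=O)[Se]c1ccccc1)CC1(C)C=CC(=O)C=C1
F3 | step 12 | (4S,5R,7R,8S,10S)-8-hydroxy-4,5-dimethyl-7-(prop-1-en-2-yl)-2-[(triisopropylsilyl)oxy]-cis-decal-2-en-9-one | C=C(C)[C@H]1C[C@@]2(C)[C@H](CC(O[Si](C(C)C)(C(C)C)C(C)C)=C[C@@H]2C)C(=O)[C@H]1O
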